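**Plan**
- Retrosynthetic cuts, in order: the O1–C2 bond of ring C; the bond from C6 of ring A to the bridging CH2 (and on to pyrone C3); the two ring A–acyl bonds (C8–CO and C4a–C4), made as aryl–carbinol bonds; the pyrone ring, cut into pentan-3-one and a malonyl unit.
- Forward order: the pyrone ring is made first on its own (steps 1–2); ring A is phloroglucinol, which as its tris-MOM ether receives the 3-methylbut-2-enoyl arm and then the cinnamoyl arm (steps 3–7); the methylene bridge joins the pyrone to ring A (step 8); ring C closes last (step 9).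
- Enabling feature: C2 is the β-carbon of a cinnamoyl unit whose carbonyl C4 sits on C4a of ring A, and the phenol oxygen that becomes O1 sits on C8a, directly between the acyl-bearing carbons C4a and C8, so conjugate addition closes a six-membered ring.
- Stereochemistry: the only stereocentre, C2 (S), is set in the last step by the chalcone isomerase active site; no later step can racemise it.

Key step: step 9

Assumption: the chalcones 14 and 18 close only slowly without a catalyst when kept cold at or below neutral pH, so they are taken on without storage; the carbinol centres of 9 and 12 are left uncontrolled because step 6 removes them.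

**Step 1**
Reactants: 1 pentan-3-one
Product: 2 (Z)-trimethyl(pent-2-en-3-yloxy)silane
Conditions: TMSOTf, Et3N, CH2Cl2, 0 °C
Reagents that add atoms: trimethylsilyl trifluoromethanesulfonate, C[Si](C)(C)OS(=O)(=O)C(F)(F)F
Why: Silyl enol ether formation by soft enolisation of a symmetrical ketone, so only one regioisomer can arise and the alkene geometry is of no consequence for step 2.

**Step 2**
Reactants: 2 (Z)-trimethyl(pent-2-en-3-yloxy)silane; 3 malonyl dichloride
Product: 4 6-ethyl-4-hydroxy-5-methyl-2H-pyran-2-one
Conditions: Et2O, −78 → 25 °C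
Reagents that add atoms: none
Why: Pyrone annulation of a silyl enol ether with malonyl dichloride (C-acylation by one acyl chloride, then O-acylative lactonisation of the enolised ethyl ketone onto the other), which places ethyl on C6 and methyl on C5 of the 4-hydroxy-2-pyrone.

**Step 3**
Reactants: 5 phloroglucinol
Product: 6 1,3,5-tris(methoxymethoxy)benzene
Conditions: NaH, MOMCl, DMF, 0 → 25 °C
Reagents that add atoms: chloromethyl methyl ether, COCCl
Why: Williamson-type O-alkylation of the phenoxide with the hard electrophile MOMCl should give the tris-acetal, whose three ring CH positions are equivalent and each flanked by two directing groups.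

**Step 4**
Reactants: 6 1,3,5-tris(methoxymethoxy)benzene; 7 3-methylbut-2-enal
Product: 9 racemic 3-methyl-1-[2,4,6-tris(methoxymethoxy)phenyl]but-2-en-1-ol, via aryllithium 8 (not isolated)
Conditions: n-BuLi, THF, 0 °C; then 7, −78 → 0 °C; H2O
Reagents that add atoms: none
Why: Directed ortho-metalation between two OMOM groups followed by 1,2-addition of the aryllithium to the enal; the carbinol centre forms racemic and is removed by oxidation in step 6.

**Step 5**
Reactants: 9 racemic 3-methyl-1-[2,4,6-tris(methoxymethoxy)phenyl]but-2-en-1-ol; 10 (E)-cinnamaldehyde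
Product: 12 (E)-1-[3-(1-hydroxy-3-methylbut-2-enyl)-2,4,6-tris(methoxymethoxy)phenyl]-3-phenylprop-2-en-1-ol (diastereomer mixture), via dilithio alkoxide 11 (not isolated)
Conditions: n-BuLi (2.2 equiv), TMEDA, THF, 0 °C; then 10, −78 → 0 °C; H2O
Reagents that add atoms: none
Why: Second directed ortho-metalation, in which the first equivalent of base forms the lithium alkoxide and the second lithiates one of the two equivalent ring positions lying between two OMOM groups, followed by 1,2-addition to the enal; the new carbinol centre is uncontrolled and is erased in step 6.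

**Step 6**
Reactants: 12 (E)-1-[3-(1-hydroxy-3-methylbut-2-enyl)-2,4,6-tris(methoxymethoxy)phenyl]-3-phenylprop-2-en-1-ol
Product: 13 (E)-1-[3-(3-methylbut-2-enoyl)-2,4,6-tris(methoxymethoxy)phenyl]-3-phenylprop-2-en-1-one
Conditions: MnO2 (activated, excess), CH2Cl2, 25 °C
Reagents that add atoms: none
Why: MnO2 oxidation of allylic/benzylic alcohols; both carbinols are allylic as well as benzylic, so both should be oxidised under neutral conditions that leave the acetals and the E-alkene untouched.

**Step 7**
Reactants: 13 (E)-1-[3-(3-methylbut-2-enoyl)-2,4,6-tris(methoxymethoxy)phenyl]-3-phenylprop-2-en-1-one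
Product: 14 (E)-1-[2,4,6-trihydroxy-3-(3-methylbut-2-enoyl)phenyl]-3-phenylprop-2-en-1-one
Conditions: HCl (cat.), MeOH, 0 → 25 °C
Reagents that add atoms: none
Why: Acid-catalysed methanolysis (transacetalisation) of aryl MOM ethers, all three of which lie ortho to a carbonyl group and cleave under mild conditions, while ring closure of o-hydroxyaryl enones of this kind calls for base or hot strong acid, so cold dilute acid should leave both enone arms open.

**Step 8**
Reactants: 14 (E)-1-[2,4,6-trihydroxy-3-(3-methylbut-2-enoyl)phenyl]-3-phenylprop-2-en-1-one; 4 6-ethyl-4-hydroxy-5-methyl-2H-pyran-2-one; 15 N,N-dimethylmethyleneiminium iodide (Eschenmoser's salt)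
Product: 18 (E)-1-[3-[(6-ethyl-4-hydroxy-5-methyl-2-oxo-2H-pyran-3-yl)methyl]-2,4,6-trihydroxy-5-(3-methylbut-2-enoyl)phenyl]-3-phenylprop-2-en-1-one, via pyrone Mannich base 16 (not isolated), via methylidenepyrandione 17 (not isolated)
Conditions: 4 + 15, MeCN, 25 °C; then 14, 40 °C
Reagents that add atoms: none
Why: Three-component carba-Betti coupling (Mannich aminomethylation of pyrone C3, loss of dimethylamine to the methylidenepyrandione, Michael-type addition of the only unsubstituted ring carbon of 14), the reaction type by which methylene-bridged pyrone–acylphloroglucinol heterodimers are assembled.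

**Step 9**
Reactants: 18 (E)-1-[3-[(6-ethyl-4-hydroxy-5-methyl-2-oxo-2H-pyran-3-yl)methyl]-2,4,6-trihydroxy-5-(3-methylbut-2-enoyl)phenyl]-3-phenylprop-2-en-1-one
Product: 19 (2S)-6-[(6-ethyl-4-hydroxy-5-methyl-2-oxo-2H-pyran-3-yl)methyl]-5,7-dihydroxy-8-(3-methylbut-2-enoyl)-2-phenyl-2,3-dihydro-4H-chromen-4-one (CNP0311807.1)
Conditions: chalcone isomerase (Medicago sativa enzyme or an evolved variant, high loading), KH2PO4/K2HPO4 buffer (50 mM, pH 6.5), DMSO (5% v/v), 10 °C
Reagents that add atoms: none
Why: Proposed new method: the isomerase is expected to take the cinnamoyl arm of 18 into its active-site cleft, place the deprotonated phenol oxygen that lies between the two acyl groups above one face of the enone and add it to the β-carbon, after which the enolate is protonated at C3; the closest known reaction type is the chalcone isomerase cyclisation of 2',4',6'-trihydroxychalcones such as naringenin chalcone and pinocembrin chalcone to (2S)-flavanones, which has not been shown for a chalcone substituted at both ring positions flanking the 4'-hydroxyl. Ring C closes in a 6-endo-trig oxa-Michael mode, forming the O1–C2 bond. The configuration at C2 is under catalyst control, since the active site should expose only the face of the β-carbon that leads to (2S), and no other stereocentre is present. The step needs site selectivity (the oxygen between the acyl groups, not the one beside the methylene bridge), chemoselectivity (the cinnamoyl arm, not the 3-methylbut-2-enoyl arm) and face selectivity. In the substrate, the β,β-dimethyl enone is the poorer acceptor and lacks the aryl group the enzyme binds, the bulky pyronylmethyl group should only fit pointing out of the cleft so that the inter-acyl oxygen faces the catalytic residues, and the oxygen beside the bridge is tied up in hydrogen bonding to the pyrone. Running cold, slightly below neutral pH and with much enzyme should keep the uncatalysed racemic closure slow, and a variant with a wider cleft may have to be evolved.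

**Compound list**
1 | pentan-3-one | CCC(=O)CC | starting material
2 | (Z)-trimethyl(pent-2-en-3-yloxy)silane | C/C=C(\O[Si](C)(C)C)CC | intermediate
3 | malonyl dichloride | O=C(Cl)CC(=O)Cl | starting material
4 | 6-ethyl-4-hydroxy-5-methyl-2H-pyran-2-one | CCc1oc(=O)cc(O)c1C | intermediate
5 | phloroglucinol (benzene-1,3,5-triol) | Oc1cc(O)cc(O)c1 | starting material
6 | 1,3,5-tris(methoxymethoxy)benzene | COCOc1cc(OCOC)cc(OCOC)c1 | intermediate
7 | 3-methylbut-2-enal | CC(C)=CC=O | starting material
8 | [2,4,6-tris(methoxymethoxy)phenyl]lithium | [Li]c1c(OCOC)cc(OCOC)cc1OCOC | intermediate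
9 | racemic 3-methyl-1-[2,4,6-tris(methoxymethoxy)phenyl]but-2-en-1-ol | CC(C)=CC(O)c1c(OCOC)cc(OCOC)cc1OCOC | intermediate
10 | (E)-cinnamaldehyde ((E)-3-phenylprop-2-enal) | O=C/C=C/c1ccccc1 | starting material
11 | lithium 1-[3-lithio-2,4,6-tris(methoxymethoxy)phenyl]-3-methylbut-2-en-1-olate | CC(C)=CC(O[Li])c1c(OCOC)cc(OCOC)c([Li])c1OCOC | intermediate
12 | (E)-1-[3-(1-hydroxy-3-methylbut-2-enyl)-2,4,6-tris(methoxymethoxy)phenyl]-3-phenylprop-2-en-1-ol (diastereomer mixture, carbinol centres unassigned) | CC(C)=CC(O)c1c(OCOC)cc(OCOC)c(C(O)/C=C/c2ccccc2)c1OCOC | intermediate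
13 | (E)-1-[3-(3-methylbut-2-enoyl)-2,4,6-tris(methoxymethoxy)phenyl]-3-phenylprop-2-en-1-one | CC(C)=CC(=O)c1c(OCOC)cc(OCOC)c(C(=O)/C=C/c2ccccc2)c1OCOC | intermediate
14 | (E)-1-[2,4,6-trihydroxy-3-(3-methylbut-2-enoyl)phenyl]-3-phenylprop-2-en-1-one | CC(C)=CC(=O)c1c(O)cc(O)c(C(=O)/C=C/c2ccccc2)c1O | intermediate
15 | N,N-dimethylmethyleneiminium iodide (Eschenmoser's salt) | C[N+](C)=C.[I-] | starting material
16 | 3-[(dimethylamino)methyl]-6-ethyl-4-hydroxy-5-methyl-2H-pyran-2-one | CCc1oc(=O)c(CN(C)C)c(O)c1C | intermediate
17 | 6-ethyl-5-methyl-3-methylidene-2H-pyran-2,4(3H)-dione | CCC1=C(C)C(=O)C(=C)C(=O)O1 | intermediate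
18 | (E)-1-[3-[(6-ethyl-4-hydroxy-5-methyl-2-oxo-2H-pyran-3-yl)methyl]-2,4,6-trihydroxy-5-(3-methylbut-2-enoyl)phenyl]-3-phenylprop-2-en-1-one | CCc1oc(=O)c(Cc2c(O)c(C(=O)C=C(C)C)c(O)c(C(=O)/C=C/c3ccccc3)c2O)c(O)c1C | intermediate
19 | (2S)-6-[(6-ethyl-4-hydroxy-5-methyl-2-oxo-2H-pyran-3-yl)methyl]-5,7-dihydroxy-8-(3-methylbut-2-enoyl)-2-phenyl-2,3-dihydro-4H-chromen-4-one (CNP0311807.1) | CCc1oc(=O)c(Cc2c(O)c(C(=O)C=C(C)C)c3c(c2O)C(=O)C[C@@H](c2ccccc2)O3)c(O)c1C | target

**Totals**
Total step count: 9. Longest linear sequence: 7 steps (steps 3 to 9, from phloroglucinol 5); the pyrone branch (steps 1 and 2) joins at step 8.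

**Steps most likely to fail**

Step 9 (the step that carries the label). The enzyme may not accept a chalcone flanked on both sides of its 4'-hydroxyl. Turnover would then be slow, the uncatalysed closure would erode the enantiomeric purity, or closure could run through the wrong phenol oxygen. The fallback sets out from 18 and uses the known uncatalysed isomerisation of 6'-hydroxychalcones in weakly basic aqueous buffer (KH2PO4/K2HPO4, pH 7.5–8, MeOH as cosolvent, 25 °C). This should give the racemic flavanone F1, purified by ordinary chromatography. Resolution by preparative HPLC on a chiral stationary phase (amylose tris(3,5-dimethylphenylcarbamate)), a known way to separate flavanone enantiomers, then gives the (2S)-enantiomer and the (2R)-enantiomer F2, which is set aside. The fallback comes back to the route at 19.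

Step 8. The methylidenepyrandione may be intercepted by a second molecule of pyrone faster than by the electron-poor ring of 14, so homodimerisation of the pyrone would consume the electrophile. The fallback reverses the roles of the partners and sets out from 14. Aminomethylation of its free ring carbon with 15 (MeCN, 0 °C) should give the aryl Mannich base (E)-1-[3-[(dimethylamino)methyl]-2,4,6-trihydroxy-5-(3-methylbut-2-enoyl)phenyl]-3-phenylprop-2-en-1-one F3, kept as its hydroiodide. Warming F3 with pyrone 4 (dioxane, 60 °C) should expel dimethylamine to give the ortho-quinone methide 3,5-dihydroxy-6-methylidene-2-(3-methylbut-2-enoyl)-4-[(E)-3-phenylprop-2-enoyl]cyclohexa-2,4-dien-1-one F4. This is trapped by the nucleophilic C3 of 4, the known use of phenolic Mannich bases to alkylate 4-hydroxypyranones. The fallback comes back to the route at 18.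

Step 7. While the acetals are being cleaved, the freed phenols may add to either enone under acid catalysis (ring closure of the cinnamoyl or the 3-methylbut-2-enoyl arm), or methanol may add to an enone. The fallback sets out from 13 and avoids protic acid. Treatment with TMSOTf and 2,2'-bipyridyl (CH2Cl2, 0 °C), a known base-buffered exchange of aryl MOM ethers for silyl ethers, should give the tris(trimethylsilyl) ether (E)-1-[3-(3-methylbut-2-enoyl)-2,4,6-tris(trimethylsilyloxy)phenyl]-3-phenylprop-2-en-1-one F5. Neutral hydrolysis with water at 25 °C then gives the free phenols. The fallback comes back to the route at 14.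

Further compounds
F1 | step 9 | racemic 6-[(6-ethyl-4-hydroxy-5-methyl-2-oxo-2H-pyran-3-yl)methyl]-5,7-dihydroxy-8-(3-methylbut-2-enoyl)-2-phenyl-2,3-dihydro-4H-chromen-4-one | CCc1oc(=O)c(Cc2c(O)c(C(=O)C=C(C)C)c3c(c2O)C(=O)CC(c2ccccc2)O3)c(O)c1C
F2 | step 9 | (2R)-6-[(6-ethyl-4-hydroxy-5-methyl-2-oxo-2H-pyran-3-yl)methyl]-5,7-dihydroxy-8-(3-methylbut-2-enoyl)-2-phenyl-2,3-dihydro-4H-chromen-4-one | CCc1oc(=O)c(Cc2c(O)c(C(=O)C=C(C)C)c3c(c2O)C(=O)C[C@H](c2ccccc2)O3)c(O)c1C
F3 | step 8 | (E)-1-[3-[(dimethylamino)methyl]-2,4,6-trihydroxy-5-(3-methylbut-2-enoyl)phenyl]-3-phenylprop-2-en-1-one | CN(C)Cc1c(O)c(C(=O)C=C(C)C)c(O)c(C(=O)/C=C/c2ccccc2)c1O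
F4 | step 8 | 3,5-dihydroxy-6-methylidene-2-(3-methylbut-2-enoyl)-4-[(E)-3-phenylprop-2-enoyl]cyclohexa-2,4-dien-1-one | C=C1C(=O)C(C(=O)C=C(C)C)=C(O)C(C(=O)/C=C/c2ccccc2)=C1O
F5 | step 7 | (E)-1-[3-(3-methylbut-2-enoyl)-2,4,6-tris(trimethylsilyloxy)phenyl]-3-phenylprop-2-en-1-one | CC(C)=CC(=O)c1c(O[Si](C)(C)C)cc(O[Si](C)(C)C)c(C(=O)/C=C/c2ccccc2)c1O[Si](C)(C)C
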